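**Plan**
- Retrosynthesis (chromene numbering): the O1–C2 bond of the pyran is cut first, returning the C3=C4 alkene to a prenyl CH2–CH=; then the aryl–carbonyl bond at C6; last the aryl–prenyl bond C4a–C4.
- Forward: 5-methoxyresorcinol is MOM-protected and prenylated between the two MOM ethers. It is then metalated at a remaining ring CH and acylated with an (S)-3-silyloxy Weinreb amide. Acid removes all three protecting groups, and DDQ closes the pyran, the only ring made, in the last step.
- Enabling feature: the 2,2-dimethyl-2H-pyran ring (O1, C2, C3, C4, C4a, C8a) is fused to the benzene ring through C4a–C8a, so O1 (on C8a) and C4 (on C4a) are ortho. C4–C3–C2(CH3)2 is a prenyl group and O1 a phenol oxygen, so the ring is an ortho-prenylphenol less two hydrogens.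
- Stereochemistry: the single stereocentre, (S) at the side-chain carbinol, comes from commercial ethyl (S)-3-hydroxy-3-phenylpropanoate; no bond at this carbon is made or broken.

Key step: step 7

Assumption: the chiral ester is bought enantiopure; chromene locants (O1 to C8a) are used for the target and phenyl locants (C1 = acyl-bearing carbon) for the open-chain precursors.

**Step 1**
Reactants: 1 5-methoxyresorcinol
Product: 2 1-methoxy-3,5-bis(methoxymethoxy)benzene
Conditions: MOMCl (3.0 equiv), i-Pr2NEt (4.0 equiv), CH2Cl2, 0 °C to rt
Reagents that add atoms: chloromethyl methyl ether (MOMCl), COCCl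
Why: Base-mediated O-alkylation of both phenols with the reactive α-chloro ether (MOM protection) should be clean, and the two acetal ethers made here are the directing groups for both later metalations.

**Step 2**
Reactants: 2 1-methoxy-3,5-bis(methoxymethoxy)benzene; 3 prenyl bromide
Product: 5 5-methoxy-1,3-bis(methoxymethoxy)-2-(3-methylbut-2-en-1-yl)benzene, via aryllithium 4 (not isolated)
Conditions: n-BuLi (1.1 equiv), THF, 0 °C, 1 h; then 3 (1.3 equiv), −78 °C to rt
Reagents that add atoms: none
Why: Directed ortho-metalation should take place at the ring CH flanked by the two MOM ethers, the site activated by two chelating directors instead of one MOM and one weaker methoxy group, and the aryllithium is then alkylated at the primary carbon of the allylic bromide (SN2) to give the C-prenyl arene.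

**Step 3**
Reactants: 6 ethyl (S)-3-hydroxy-3-phenylpropanoate
Product: 7 (S)-3-hydroxy-N-methoxy-N-methyl-3-phenylpropanamide
Conditions: MeNHOMe·HCl (2.0 equiv), i-PrMgCl (5.0 equiv), THF, −20 to 0 °C; then 1 M aq HCl
Reagents that add atoms: N,O-dimethylhydroxylamine hydrochloride, CNOC.Cl
Why: Weinreb amide formation by aminolysis of the ester with the chloromagnesium amide made in the flask is a standard transformation that tolerates the free secondary alcohol as its magnesium alkoxide and does not touch the stereocentre.

**Step 4**
Reactants: 7 (S)-3-hydroxy-N-methoxy-N-methyl-3-phenylpropanamide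
Product: 8 (S)-3-[(tert-butyldimethylsilyl)oxy]-N-methoxy-N-methyl-3-phenylpropanamide
Conditions: TBSCl (1.3 equiv), imidazole (2.5 equiv), DMF, rt
Reagents that add atoms: tert-butyldimethylsilyl chloride (TBSCl), CC(C)(C)[Si](C)(C)Cl
Why: Silylation of the secondary benzylic alcohol with imidazole (TBS protection) removes the only acidic proton of the amide so that the aryllithium of the next step is not quenched, and the configuration is retained because the C–O bond is not involved.

**Step 5**
Reactants: 5 5-methoxy-1,3-bis(methoxymethoxy)-2-(3-methylbut-2-en-1-yl)benzene; 8 (S)-3-[(tert-butyldimethylsilyl)oxy]-N-methoxy-N-methyl-3-phenylpropanamide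
Product: 11 (S)-3-[(tert-butyldimethylsilyl)oxy]-1-[6-methoxy-2,4-bis(methoxymethoxy)-3-(3-methylbut-2-en-1-yl)phenyl]-3-phenylpropan-1-one, via aryllithium 9 (not isolated), via tetrahedral lithium alkoxide 10 (not isolated)
Conditions: 5 (1.2 equiv), n-BuLi (1.2 equiv), TMEDA (1.2 equiv), THF, 0 °C, 1 h; then 8 (1.0 equiv), −78 to 0 °C; sat. aq NH4Cl
Reagents that add atoms: none
Why: Directed ortho-metalation of 5 can only occur on the ring at the two equivalent CH positions between the methoxy group and a MOM ether, and the resulting aryllithium adds once to the N-methoxy-N-methylamide (Weinreb ketone synthesis) to give a chelated tetrahedral alkoxide that is stable until the quench, which prevents over-addition and leaves the silyloxy stereocentre untouched.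

**Step 6**
Reactants: 11 (S)-3-[(tert-butyldimethylsilyl)oxy]-1-[6-methoxy-2,4-bis(methoxymethoxy)-3-(3-methylbut-2-en-1-yl)phenyl]-3-phenylpropan-1-one
Product: 12 (S)-1-[2,4-dihydroxy-6-methoxy-3-(3-methylbut-2-en-1-yl)phenyl]-3-hydroxy-3-phenylpropan-1-one
Conditions: HCl (1.25 M in MeOH), MeOH, 0 °C to rt (up to 40 °C if the second MOM ether is slow)
Reagents that add atoms: none
Why: Acid-catalysed acetal exchange with methanol cleaves both aryl MOM ethers and acid methanolysis cleaves the secondary TBS ether in the same operation (global deprotection), while dilute acid at low temperature should spare the prenyl alkene and the β-hydroxy ketone, whose carbinol C–O bond is not ionised so that the (S) configuration is kept.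

**Step 7**
Reactants: 12 (S)-1-[2,4-dihydroxy-6-methoxy-3-(3-methylbut-2-en-1-yl)phenyl]-3-hydroxy-3-phenylpropan-1-one
Product: 14 (S)-3-hydroxy-1-(5-hydroxy-7-methoxy-2,2-dimethyl-2H-chromen-6-yl)-3-phenylpropan-1-one, via vinyl ortho-quinone methide 13 (not isolated)
Conditions: DDQ (1.1 equiv), 1,4-dioxane, rt to 60 °C
Reagents that add atoms: none
Why: DDQ forms a charge-transfer complex with the electron-rich ring and takes hydride from the benzylic CH2 of the prenyl group, the cation being stabilised by the flanking oxygen atoms, and loss of the proton of the non-chelated hydroxyl gives vinyl ortho-quinone methide 13. Its cisoid 1-oxatriene (O=C8a–C4a=C4–C3=C2) closes by a thermal disrotatory oxa-6π electrocyclisation that forms the O1–C2 bond, leaves the C3=C4 alkene and restores the aromatic ring. The closest known reaction type is the DDQ dehydrogenative cyclisation of ortho-prenylphenols to 2,2-dimethyl-2H-chromenes, which is well known for prenylated 2-acylresorcinols. The pyran ring, the only ring formed, is thus closed in a pericyclic six-electron mode across six atoms (O1, C8a, C4a, C4, C3, C2), and no stereocentre arises because C2 carries two methyl groups. The step needs site selectivity between the two hydroxyls that flank the prenyl group, and the substrate secures it: the hydroxyl ortho to the ketone is held in a hydrogen bond to the carbonyl oxygen, so the quinone methide that keeps this chelate, with its carbonyl at the free and more acidic para oxygen, is favoured and the closure falls on that oxygen (O1). It also needs chemoselectivity over the side-chain carbinol, which a non-activated 1-phenylalkanol provides because it is a far poorer hydride donor than the prenylphenol, while the absence of added acid or base protects the β-hydroxy ketone from dehydration.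

**Compound list**
1 | 5-methoxyresorcinol (5-methoxybenzene-1,3-diol) | COc1cc(O)cc(O)c1 | starting material
2 | 1-methoxy-3,5-bis(methoxymethoxy)benzene | COCOc1cc(OC)cc(OCOC)c1 | intermediate
3 | prenyl bromide (1-bromo-3-methylbut-2-ene) | CC(C)=CCBr | starting material
4 | [4-methoxy-2,6-bis(methoxymethoxy)phenyl]lithium (not isolated) | [Li]c1c(OCOC)cc(OC)cc1OCOC | intermediate
5 | 5-methoxy-1,3-bis(methoxymethoxy)-2-(3-methylbut-2-en-1-yl)benzene | COCOc1cc(OC)cc(OCOC)c1CC=C(C)C | intermediate
6 | ethyl (S)-3-hydroxy-3-phenylpropanoate | CCOC(=O)C[C@H](O)c1ccccc1 | starting material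
7 | (S)-3-hydroxy-N-methoxy-N-methyl-3-phenylpropanamide | CON(C)C(=O)C[C@H](O)c1ccccc1 | intermediate
8 | (S)-3-[(tert-butyldimethylsilyl)oxy]-N-methoxy-N-methyl-3-phenylpropanamide | CON(C)C(=O)C[C@H](O[Si](C)(C)C(C)(C)C)c1ccccc1 | intermediate
9 | [6-methoxy-2,4-bis(methoxymethoxy)-3-(3-methylbut-2-en-1-yl)phenyl]lithium (not isolated) | [Li]c1c(OC)cc(OCOC)c(CC=C(C)C)c1OCOC | intermediate
10 | lithium (3S)-3-[(tert-butyldimethylsilyl)oxy]-1-[methoxy(methyl)amino]-1-[6-methoxy-2,4-bis(methoxymethoxy)-3-(3-methylbut-2-en-1-yl)phenyl]-3-phenylpropan-1-olate (either configuration at C1; not isolated) | [Li]OC(N(C)OC)(C[C@H](O[Si](C)(C)C(C)(C)C)c1ccccc1)c1c(OC)cc(OCOC)c(CC=C(C)C)c1OCOC | intermediate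
11 | (S)-3-[(tert-butyldimethylsilyl)oxy]-1-[6-methoxy-2,4-bis(methoxymethoxy)-3-(3-methylbut-2-en-1-yl)phenyl]-3-phenylpropan-1-one | COCOc1cc(OC)c(C(=O)C[C@H](O[Si](C)(C)C(C)(C)C)c2ccccc2)c(OCOC)c1CC=C(C)C | intermediate
12 | (S)-1-[2,4-dihydroxy-6-methoxy-3-(3-methylbut-2-en-1-yl)phenyl]-3-hydroxy-3-phenylpropan-1-one | COc1cc(O)c(CC=C(C)C)c(O)c1C(=O)C[C@H](O)c1ccccc1 | intermediate
13 | (3S)-3-hydroxy-1-[2-hydroxy-6-methoxy-3-(3-methylbut-2-en-1-ylidene)-4-oxocyclohexa-1,5-dien-1-yl]-3-phenylpropan-1-one (vinyl ortho-quinone methide; not isolated) | COC1=CC(=O)C(=CC=C(C)C)C(O)=C1C(=O)C[C@H](O)c1ccccc1 | intermediate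
14 | (S)-3-hydroxy-1-(5-hydroxy-7-methoxy-2,2-dimethyl-2H-chromen-6-yl)-3-phenylpropan-1-one | COc1cc2c(c(O)c1C(=O)C[C@H](O)c1ccccc1)C=CC(C)(C)O2 | target

**Step count**
Total: 7 steps. Longest linear sequence: 5 steps (steps 1, 2, 5, 6, 7; the amide branch, steps 3 and 4, joins at step 5).

**Steps most likely to fail**

Step 5. The base may remove a proton from the doubly activated benzylic-allylic CH2 of the prenyl group instead of the ring CH, so that the wrong carbanion is acylated or the alkene migrates into conjugation. The fallback sets out from 5. Bromination with NBS (1.0 equiv, CH2Cl2, −78 °C) should occur at one of the two equivalent, highly activated ring positions in preference to the alkene and give 2-bromo-1-methoxy-3,5-bis(methoxymethoxy)-4-(3-methylbut-2-en-1-yl)benzene F1. Bromine–lithium exchange with t-BuLi (2 equiv, THF, −78 °C) then generates aryllithium 9 at a temperature at which no proton is removed from the side chain. Addition of 8 and the same quench return to the route at ketone 11.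

Step 6. Acid-promoted side reactions may outrun cleavage of the slower MOM ether: addition of a phenol to the protonated prenyl alkene (chroman formation), or dehydration of the β-oxygenated ketone followed by flavanone closure, which would also erase the stereocentre. The fallback sets out from 11. The two aryl MOM ethers are removed without protic acid by TMSOTf and 2,2'-bipyridyl (CH2Cl2, 0 °C to rt, then water), which turns them into silyl ethers that hydrolyse on work-up. This gives (S)-3-[(tert-butyldimethylsilyl)oxy]-1-[2,4-dihydroxy-6-methoxy-3-(3-methylbut-2-en-1-yl)phenyl]-3-phenylpropan-1-one F2. The silyl ether is then cleaved with HF·pyridine in THF/pyridine at 0 °C, which rejoins the route at 12.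

Step 7. The quinone may oxidise unselectively (attack on the electron-rich chromene formed, or phenol coupling), and the acidic hydroquinone formed may promote dehydration of the β-hydroxy ketone. The fallback sets out from 12 and replaces hydride abstraction by electrophilic selenoetherification. N-(Phenylseleno)phthalimide with catalytic camphorsulfonic acid (CH2Cl2, 0 °C) lets the free hydroxyl para to the ketone open the seleniranium ion at the tertiary carbon (6-endo). This gives (S)-3-hydroxy-1-[5-hydroxy-7-methoxy-2,2-dimethyl-3-(phenylselanyl)-3,4-dihydro-2H-chromen-6-yl]-3-phenylpropan-1-one F3 as a mixture of epimers at the selenium-bearing carbon. Oxidation with H2O2 (THF, 0 °C to rt) and syn elimination of the selenoxide towards the benzylic C4 hydrogens (C2 has none) gives the same O1–C2 bond and C3=C4 alkene and arrives at target 14.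

**Further compounds**
F1 | step 5 | 2-bromo-1-methoxy-3,5-bis(methoxymethoxy)-4-(3-methylbut-2-en-1-yl)benzene | COc1cc(OCOC)c(CC=C(C)C)c(OCOC)c1Br
F2 | step 6 | (S)-3-[(tert-butyldimethylsilyl)oxy]-1-[2,4-dihydroxy-6-methoxy-3-(3-methylbut-2-en-1-yl)phenyl]-3-phenylpropan-1-one | COc1cc(O)c(CC=C(C)C)c(O)c1C(=O)C[C@H](O[Si](C)(C)C(C)(C)C)c1ccccc1
F3 | step 7 | (S)-3-hydroxy-1-[5-hydroxy-7-methoxy-2,2-dimethyl-3-(phenylselanyl)-3,4-dihydro-2H-chromen-6-yl]-3-phenylpropan-1-one | COc1cc2c(c(O)c1C(=O)C[C@H](O)c1ccccc1)CC([Se]c1ccccc1)C(C)(C)O2
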